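**Strategy.** The cyclohexene is disconnected by an exo-selective, boron-templated asymmetric Diels–Alder reaction between a flavone-bound 3-methylbuta-1,3-dienyl unit and a 2'-hydroxychalcone that already carries the dimethylpyran ring. That pyran is the pivot: its C4 is attached to an aromatic carbon flanked by two phenolic oxygens, so it is traced back to the formyl carbon of 3-acetyl-2,6-dihydroxybenzaldehyde. In one operation a Petasis borono-Mannich/amine-elimination/oxa-6π cascade with 2-methylprop-1-enylboronic acid forms the C3=C4 alkene and the O1–C2 bond to the gem-dimethyl carbon, closing the ring from a monocyclic salicylaldehyde and leaving the acetyl-chelated phenol free.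

Key step: step 2

Assumption (remark on the chemistry): the (R)-VANOL–boron template is taken to expose the Cα-Re face of the chelated s-cis chalcone, which corresponds to the (1S,5R,6S) adduct; should the sense of induction prove opposite, (S)-VANOL would be used with no other change.

**Step 1**
Reactants: 1 2,4-dihydroxyacetophenone
Product: 2 3-acetyl-2,6-dihydroxybenzaldehyde
Conditions: HMTA (2 equiv), AcOH, 100 °C; then 3 M HCl, 90 °C
Reagents that add atoms: hexamethylenetetramine C1N2CN3CN1CN(C2)C3; water O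
Why: Duff formylation, in which the HMTA-derived iminium should attack C3 of the chelated resacetophenone (the site between the two hydroxyls, as in its Claisen and Mannich chemistry) and hydrolysis of the benzylic iminium gives the aldehyde, any 5-formyl isomer being removed by crystallisation.

**Step 2**
Reactants: 2 3-acetyl-2,6-dihydroxybenzaldehyde; 3 (2-methylprop-1-en-1-yl)boronic acid
Product: 6 1-(5-hydroxy-2,2-dimethyl-2H-chromen-6-yl)ethanone, via Petasis allylic amine 4 (not isolated), via o-quinone methide 5 (not isolated)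
Conditions: 3 (1.5 equiv), Bn2NH (0.4 equiv), 1,4-dioxane, 90 °C, sealed tube
Reagents that add atoms: none
Why: Bn2NH condenses with the aldehyde (far more electrophilic than the chelated aryl ketone) to an iminium, a flanking phenol binds the boronic acid as a tetracoordinate boronate that delivers its isobutenyl group to the iminium carbon (Petasis borono-Mannich) to give allylic amine 4, and on heating 4 expels Bn2NH, which turns over, to form o-quinone methide 5, whose thermal disrotatory oxa-6π electrocyclisation makes the O–C(CH3)2 bond while the former formyl carbon becomes C4 of the new C3=C4 alkene. The closest known reaction is the amine-catalysed Petasis condensation of salicylaldehydes with alkenylboronic acids to 2H-chromenes, and 5 is the same intermediate as in the classical resacetophenone/prenal chromenylation. The one ring is closed in the 6π-electrocyclic (formally 6-endo) mode and no stereocentre is created. The step needs regioselection between the two phenolic oxygens that flank the formyl group: the 2-OH is locked in a hydrogen bond to the acetyl carbonyl, so the quinone methide is expected to form and close through the para oxygen, giving the 5-hydroxy-6-acetyl chromene and keeping the chelating OH free for the later boron template.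

**Step 3**
Reactants: 7 2,4-dihydroxybenzaldehyde
Product: 8 2,4-bis(prop-2-en-1-yloxy)benzaldehyde
Conditions: allyl bromide (2.5 equiv), K2CO3, DMF, 60 °C
Reagents that add atoms: allyl bromide C=CCBr
Why: Williamson etherification of both phenoxides, the excess reagent and heat also alkylating the hydrogen-bonded 2-OH.

**Step 4**
Reactants: 6 1-(5-hydroxy-2,2-dimethyl-2H-chromen-6-yl)ethanone; 8 2,4-bis(prop-2-en-1-yloxy)benzaldehyde
Product: 9 (2E)-3-[2,4-bis(prop-2-en-1-yloxy)phenyl]-1-(5-hydroxy-2,2-dimethyl-2H-chromen-6-yl)prop-2-en-1-one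
Conditions: KOH (50% aq.), EtOH, rt
Reagents that add atoms: none
Why: Claisen–Schmidt aldol condensation, with E1cB dehydration giving the thermodynamic E-enone and the base-stable chromene and allyl ethers untouched.

**Step 5**
Reactants: 8 2,4-bis(prop-2-en-1-yloxy)benzaldehyde
Product: 10 2,4-bis(prop-2-en-1-yloxy)benzoic acid
Conditions: NaClO2, NaH2PO4, 2-methylbut-2-ene, t-BuOH/H2O, rt
Reagents that add atoms: sodium chlorite [Na+].[O-]Cl=O
Why: Pinnick oxidation of the aldehyde, the alkene scavenger trapping HOCl so that the allyl ethers survive.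

**Step 6**
Reactants: 11 2,4,6-trihydroxyacetophenone
Product: 12 1-[2,6-dihydroxy-4-(methoxymethoxy)phenyl]ethanone
Conditions: MOMCl (1.05 equiv), i-Pr2NEt (1.2 equiv), CH2Cl2/THF, 0 °C
Reagents that add atoms: chloromethyl methyl ether COCCl
Why: Selective O-alkylation of the most acidic, non-chelated para hydroxyl, the two ortho hydroxyls being held by the acetyl carbonyl.

**Step 7**
Reactants: 12 1-[2,6-dihydroxy-4-(methoxymethoxy)phenyl]ethanone
Product: 13 1-[2-hydroxy-4-(methoxymethoxy)-6-(prop-2-en-1-yloxy)phenyl]ethanone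
Conditions: allyl bromide (1.1 equiv), K2CO3 (1.2 equiv), acetone, 50 °C
Reagents that add atoms: allyl bromide C=CCBr
Why: Williamson mono-alkylation of one of two equivalent hydroxyls, after which the remaining OH is strongly chelated and should resist a second alkylation.

**Step 8**
Reactants: 13 1-[2-hydroxy-4-(methoxymethoxy)-6-(prop-2-en-1-yloxy)phenyl]ethanone
Product: 14 1-[2-hydroxy-3-iodo-4-(methoxymethoxy)-6-(prop-2-en-1-yloxy)phenyl]ethanone
Conditions: NIS (1.05 equiv), DMF, 0 °C → rt
Reagents that add atoms: N-iodosuccinimide O=C1CCC(=O)N1I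
Why: Electrophilic aromatic iodination ortho to the free chelated phenol (C3), the usual halogenation site of 2-hydroxy-4,6-dialkoxyacetophenones, C5 being flanked by two alkoxy groups.

**Step 9**
Reactants: 14 1-[2-hydroxy-3-iodo-4-(methoxymethoxy)-6-(prop-2-en-1-yloxy)phenyl]ethanone
Product: 15 1-[2-hydroxy-3-iodo-4-(methoxymethoxy)-6-(prop-2-en-1-yloxy)phenyl]-5-methylhex-4-en-1-one
Conditions: LDA (2.3 equiv), THF, −78 °C; prenyl bromide (1.1 equiv), −78 → −20 °C
Reagents that add atoms: prenyl bromide CC(C)=CCBr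
Why: Alkylation of the phenoxide/enolate dianion, the enolate carbon reacting by SN2 at the primary carbon of the allylic bromide while the hindered lithium phenoxide stays unreactive.

**Step 10**
Reactants: 15 1-[2-hydroxy-3-iodo-4-(methoxymethoxy)-6-(prop-2-en-1-yloxy)phenyl]-5-methylhex-4-en-1-one; 10 2,4-bis(prop-2-en-1-yloxy)benzoic acid
Product: 17 1-[2,4-bis(prop-2-en-1-yloxy)phenyl]-3-[2-hydroxy-3-iodo-4-(methoxymethoxy)-6-(prop-2-en-1-yloxy)phenyl]-2-(3-methylbut-2-en-1-yl)propane-1,3-dione, via acid chloride 16 (not isolated)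
Conditions: 10, (COCl)2, cat. DMF, CH2Cl2, 0 °C → rt, evaporate; 15, LiHMDS (3.5 equiv), THF, −78 °C, then 16, −78 °C → rt; aq. NH4Cl
Reagents that add atoms: none
Why: Claisen-type C-aroylation of the lithium dianion, in which any aryl ester formed at the phenoxide should rearrange under the excess base (Baker–Venkataraman) to the same 2-substituted 1,3-diketone.

**Step 11**
Reactants: 17 the 1,3-diketone
Product: 18 2-[2,4-bis(prop-2-en-1-yloxy)phenyl]-7-hydroxy-8-iodo-3-(3-methylbut-2-en-1-yl)-5-(prop-2-en-1-yloxy)-4H-chromen-4-one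
Conditions: conc. HCl (5 equiv), MeOH/THF, 50 °C
Reagents that add atoms: none
Why: Acid-catalysed cyclodehydration (flavone synthesis) through the only free phenol, which places iodine at C8, with methanolysis of the MOM acetal in the same pot and the acid-stable allyl ethers retained.

**Step 12**
Reactants: 18 the 7-hydroxy-8-iodoflavone
Product: 19 2-[2,4-bis(prop-2-en-1-yloxy)phenyl]-8-iodo-3-(3-methylbut-2-en-1-yl)-4-oxo-5-(prop-2-en-1-yloxy)-4H-chromen-7-yl acetate
Conditions: Ac2O, pyridine, DMAP (cat.), CH2Cl2, rt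
Reagents that add atoms: acetic anhydride CC(=O)OC(C)=O
Why: DMAP-catalysed O-acetylation caps the phenol ortho to the future diene, where an allyl ether would undergo intramolecular Heck cyclisation onto the C8–Pd bond.

**Step 13**
Reactants: 20 2-methylbut-1-en-3-yne
Product: 21 4,4,5,5-tetramethyl-2-[(1E)-3-methylbuta-1,3-dien-1-yl]-1,3,2-dioxaborolane
Conditions: HBpin (1.1 equiv), Cp2Zr(H)Cl (5 mol%), Et3N (10 mol%), neat, sealed tube, 50 °C
Reagents that add atoms: pinacolborane CC1(C)OBOC1(C)C
Why: Zirconium-catalysed syn-hydroboration of the terminal alkyne places boron at the terminal carbon and gives the E-dienylboronate, the 1,1-disubstituted alkene being left alone.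

**Step 14**
Reactants: 19 the 8-iodoflavone 7-acetate; 21 the (E)-dienylboronate
Product: 22 2-[2,4-bis(prop-2-en-1-yloxy)phenyl]-8-[(1E)-3-methylbuta-1,3-dien-1-yl]-3-(3-methylbut-2-en-1-yl)-4-oxo-5-(prop-2-en-1-yloxy)-4H-chromen-7-yl acetate
Conditions: Pd(dppf)Cl2·CH2Cl2 (5 mol%), CsF (3 equiv), 1,4-dioxane (anhydrous), 70 °C
Reagents that add atoms: none
Why: Suzuki–Miyaura coupling with retention of the E geometry, anhydrous fluoride activation being chosen to spare the aryl acetate, and none of the allyl ethers sitting ortho to the C–Pd bond.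

**Step 15**
Reactants: 9 the chromene chalcone; 22 the flavone diene
Product: 23 2-[2,4-bis(prop-2-en-1-yloxy)phenyl]-8-[(1S,5R,6S)-5-[2,4-bis(prop-2-en-1-yloxy)phenyl]-6-(5-hydroxy-2,2-dimethyl-2H-chromene-6-carbonyl)-3-methylcyclohex-2-en-1-yl]-3-(3-methylbut-2-en-1-yl)-4-oxo-5-(prop-2-en-1-yloxy)-4H-chromen-7-yl acetate
Conditions: (R)-VANOL, BH3·THF, AcOH (1.2 equiv each), THF, rt (complex pre-formed until H2 evolution ends); 9, rt; evaporate; 22 (1.5 equiv), PhCF3, 50 °C; aq. NaHCO3 work-up; chromatography (exo from endo)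
Reagents that add atoms: none
Why: Chelation of the 2'-hydroxy ketone of 9 to the tetrahedral VANOL–boron centre lowers the enone LUMO and shields one face, so the s-cis diene should add with the usual ortho/para regiochemistry (diene C1 to Cα, CH2 to Cβ) to the exposed Cα-Re face through the exo transition state, setting C1 (S), C5 (R) and C6 (S) in one asymmetric Diels–Alder event, with the endo diastereomer removed by chromatography.

**Step 16**
Reactants: 23 the protected adduct
Product: 24 Kuwanon W
Conditions: Pd(PPh3)4 (10 mol%), K2CO3 (8 equiv), MeOH/THF, rt → 40 °C, Ar; aq. NH4Cl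
Reagents that add atoms: none
Why: Pd(0) ionises the five aryl allyl ethers to π-allyl complexes that methoxide intercepts (Tsuji–Trost deallylation) while carbonate-mediated methanolysis removes the acetate, and the all-trans ketone is the thermodynamically stable epimer at C6, so no stereocentre is at risk.

**Compound list**
1 | 2,4-dihydroxyacetophenone | CC(=O)c1ccc(O)cc1O | starting material
2 | 3-acetyl-2,6-dihydroxybenzaldehyde | CC(=O)c1ccc(O)c(C=O)c1O | intermediate
3 | (2-methylprop-1-en-1-yl)boronic acid | CC(C)=CB(O)O | starting material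
4 | 1-{3-[1-(dibenzylamino)-3-methylbut-2-en-1-yl]-2,4-dihydroxyphenyl}ethanone (racemic Petasis adduct) | CC(=O)c1ccc(O)c(C(C=C(C)C)N(Cc2ccccc2)Cc2ccccc2)c1O | intermediate (not isolated)
5 | 4-acetyl-5-hydroxy-6-(3-methylbut-2-en-1-ylidene)cyclohexa-2,4-dien-1-one (o-quinone methide) | CC(=O)C1=C(O)C(=CC=C(C)C)C(=O)C=C1 | intermediate (not isolated)
6 | 1-(5-hydroxy-2,2-dimethyl-2H-chromen-6-yl)ethanone | CC(=O)c1ccc2c(c1O)C=CC(C)(C)O2 | intermediate
7 | 2,4-dihydroxybenzaldehyde | O=Cc1ccc(O)cc1O | starting material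
8 | 2,4-bis(prop-2-en-1-yloxy)benzaldehyde | C=CCOc1ccc(C=O)c(OCC=C)c1 | intermediate
9 | (2E)-3-[2,4-bis(prop-2-en-1-yloxy)phenyl]-1-(5-hydroxy-2,2-dimethyl-2H-chromen-6-yl)prop-2-en-1-one | C=CCOc1ccc(/C=C/C(=O)c2ccc3c(c2O)C=CC(C)(C)O3)c(OCC=C)c1 | intermediate
10 | 2,4-bis(prop-2-en-1-yloxy)benzoic acid | C=CCOc1ccc(C(=O)O)c(OCC=C)c1 | intermediate
11 | 2,4,6-trihydroxyacetophenone | CC(=O)c1c(O)cc(O)cc1O | starting material
12 | 1-[2,6-dihydroxy-4-(methoxymethoxy)phenyl]ethanone | CC(=O)c1c(O)cc(OCOC)cc1O | intermediate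
13 | 1-[2-hydroxy-4-(methoxymethoxy)-6-(prop-2-en-1-yloxy)phenyl]ethanone | CC(=O)c1c(O)cc(OCOC)cc1OCC=C | intermediate
14 | 1-[2-hydroxy-3-iodo-4-(methoxymethoxy)-6-(prop-2-en-1-yloxy)phenyl]ethanone | CC(=O)c1c(O)c(I)c(OCOC)cc1OCC=C | intermediate
15 | 1-[2-hydroxy-3-iodo-4-(methoxymethoxy)-6-(prop-2-en-1-yloxy)phenyl]-5-methylhex-4-en-1-one | CC(C)=CCCC(=O)c1c(O)c(I)c(OCOC)cc1OCC=C | intermediate
16 | 2,4-bis(prop-2-en-1-yloxy)benzoyl chloride | C=CCOc1ccc(C(Cl)=O)c(OCC=C)c1 | intermediate (not isolated)
17 | 1-[2,4-bis(prop-2-en-1-yloxy)phenyl]-3-[2-hydroxy-3-iodo-4-(methoxymethoxy)-6-(prop-2-en-1-yloxy)phenyl]-2-(3-methylbut-2-en-1-yl)propane-1,3-dione (racemic, enolisable C2) | CC(C)=CCC(C(=O)c1ccc(OCC=C)cc1OCC=C)C(=O)c1c(O)c(I)c(OCOC)cc1OCC=C | intermediate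
18 | 2-[2,4-bis(prop-2-en-1-yloxy)phenyl]-7-hydroxy-8-iodo-3-(3-methylbut-2-en-1-yl)-5-(prop-2-en-1-yloxy)-4H-chromen-4-one | CC(C)=CCc1c(-c2ccc(OCC=C)cc2OCC=C)oc2c(I)c(O)cc(OCC=C)c2c1=O | intermediate
19 | 2-[2,4-bis(prop-2-en-1-yloxy)phenyl]-8-iodo-3-(3-methylbut-2-en-1-yl)-4-oxo-5-(prop-2-en-1-yloxy)-4H-chromen-7-yl acetate | CC(C)=CCc1c(-c2ccc(OCC=C)cc2OCC=C)oc2c(I)c(OC(C)=O)cc(OCC=C)c2c1=O | intermediate
20 | 2-methylbut-1-en-3-yne | C=C(C)C#C | starting material
21 | 4,4,5,5-tetramethyl-2-[(1E)-3-methylbuta-1,3-dien-1-yl]-1,3,2-dioxaborolane | C=C(C)/C=C/B1OC(C)(C)C(C)(C)O1 | intermediate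
22 | 2-[2,4-bis(prop-2-en-1-yloxy)phenyl]-8-[(1E)-3-methylbuta-1,3-dien-1-yl]-3-(3-methylbut-2-en-1-yl)-4-oxo-5-(prop-2-en-1-yloxy)-4H-chromen-7-yl acetate | CC(C)=CCc1c(-c2ccc(OCC=C)cc2OCC=C)oc2c(/C=C/C(C)=C)c(OC(C)=O)cc(OCC=C)c2c1=O | intermediate
23 | 2-[2,4-bis(prop-2-en-1-yloxy)phenyl]-8-[(1S,5R,6S)-5-[2,4-bis(prop-2-en-1-yloxy)phenyl]-6-(5-hydroxy-2,2-dimethyl-2H-chromene-6-carbonyl)-3-methylcyclohex-2-en-1-yl]-3-(3-methylbut-2-en-1-yl)-4-oxo-5-(prop-2-en-1-yloxy)-4H-chromen-7-yl acetate | CC(C)=CCc1c(-c2ccc(OCC=C)cc2OCC=C)oc2c([C@H]3C=C(C)C[C@@H](c4ccc(OCC=C)cc4OCC=C)[C@@H]3C(=O)c3ccc4c(c3O)C=CC(C)(C)O4)c(OC(C)=O)cc(OCC=C)c2c1=O | intermediate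
24 | Kuwanon W, 8-[(1S,5R,6S)-5-(2,4-dihydroxyphenyl)-6-(5-hydroxy-2,2-dimethyl-2H-chromene-6-carbonyl)-3-methylcyclohex-2-en-1-yl]-2-(2,4-dihydroxyphenyl)-5,7-dihydroxy-3-(3-methylbut-2-en-1-yl)-4H-chromen-4-one | CC(C)=CCc1c(-c2ccc(O)cc2O)oc2c([C@H]3C=C(C)C[C@@H](c4ccc(O)cc4O)[C@@H]3C(=O)c3ccc4c(c3O)C=CC(C)(C)O4)c(O)cc(O)c2c1=O | target

**Total step count:** 16 steps.
**Longest linear sequence:** 10 steps (from 11: steps 6, 7, 8, 9, 10, 11, 12, 14, 15, 16).

**Steps most likely to fail**

Step 15. The VANOL–boron template may discriminate the enone faces poorly or in the opposite sense, the exo/endo partition may be unfavourable, or the electron-rich dienophile may react too slowly at the temperature where the template is selective. The fallback sets out from 9 and 22 and gives up asymmetric induction in favour of resolution: uncatalysed thermal cycloaddition (toluene, BHT, sealed tube, about 140 °C) should give, after chromatographic removal of the endo isomer, the racemic exo adduct F1; preparative chiral SFC on an amylose-type phase would then supply the (1S,5R,6S) enantiomer, and the route is rejoined at 23.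

Step 2. Transfer of the β,β-disubstituted alkenyl group to a doubly hydrogen-bonded iminium may be slow, the amine may promote self-condensation of the formyl/acetyl pair, or ring closure may occur through the chelated oxygen. The fallback sets out from 2 and makes the same two bonds by a polar domino reaction with a temporary activating group: oxa-Michael addition/aldol condensation with 3-methylbut-2-enal (pyrrolidine/PhCO2H or K2CO3, dioxane, reflux) should give 6-acetyl-5-hydroxy-2,2-dimethyl-2H-chromene-3-carbaldehyde F2, and Tsuji–Wilkinson decarbonylation (RhCl(PPh3)3, xylene, reflux) removes the formyl group; the route is rejoined at 6.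

Step 14. Fluoride may cleave the 7-acetate, after which the freed o-dienylphenol would cycloisomerise, or the dienylboronate may protodeboronate or oligomerise before transmetalation. The fallback sets out from 19 and builds the diene in two stages: Heck reaction with 2-methylbut-3-en-2-ol (Pd(OAc)2, P(o-tol)3, Et3N, MeCN, 80 °C) should give the (E)-tertiary allylic alcohol, 2-[2,4-bis(prop-2-en-1-yloxy)phenyl]-8-[(1E)-3-hydroxy-3-methylbut-1-en-1-yl]-3-(3-methylbut-2-en-1-yl)-4-oxo-5-(prop-2-en-1-yloxy)-4H-chromen-7-yl acetate F3, and dehydration with Burgess reagent (toluene, 50 °C) gives the diene; the route is rejoined at 22.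

**Further compounds**
F1 | step 15 | racemic exo adduct, rac-(1S*,5R*,6S*)-23 (one enantiomer of the pair drawn) | CC(C)=CCc1c(-c2ccc(OCC=C)cc2OCC=C)oc2c([C@H]3C=C(C)C[C@@H](c4ccc(OCC=C)cc4OCC=C)[C@@H]3C(=O)c3ccc4c(c3O)C=CC(C)(C)O4)c(OC(C)=O)cc(OCC=C)c2c1=O
F2 | step 2 | 6-acetyl-5-hydroxy-2,2-dimethyl-2H-chromene-3-carbaldehyde | CC(=O)c1ccc2c(c1O)C=C(C=O)C(C)(C)O2
F3 | step 14 | 2-[2,4-bis(prop-2-en-1-yloxy)phenyl]-8-[(1E)-3-hydroxy-3-methylbut-1-en-1-yl]-3-(3-methylbut-2-en-1-yl)-4-oxo-5-(prop-2-en-1-yloxy)-4H-chromen-7-yl acetate | CC(C)=CCc1c(-c2ccc(OCC=C)cc2OCC=C)oc2c(/C=C/C(C)(C)O)c(OC(C)=O)cc(OCC=C)c2c1=O
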